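**Retrosynthetic overview**
1. The ring ketone is unmasked last from an exocyclic methylene (ozonolysis). The axial acetate comes from the oxan-4-one by equatorial hydride delivery and acetylation, so the β-keto-lactone and the oxanone never coexist.
2. Enabling feature: in the 2-oxabicyclo[2.2.2]octane, the methyl-bearing bridgehead carbon lies between the lactone C=O and the spiro carbon that carries the oxane oxygen. Bridgehead C–spiro C–O is therefore a latent enol ether (vinylogous carbonate), and spiro C/ring O/4-oxygenated oxane is a Prins retron.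
3. Key disconnection: bridgehead C–ketone C bond, made by attack of the enol-ether carbon on a gold-activated alkyne (6-exo-dig). The same event forms the spiro C–C3' bond (Prins) and the C4'–O bond.
4. Precursor 16 is a monocyclic 4-alkoxy-5,6-dihydropyran-2-one. It is the Mitsunobu union of β-keto-δ-lactone 12 (β-ketoimide anti-aldol/lactonisation with the Roche aldehyde) and homoallylic alcohol 3 (from trans-2,3-epoxybutane).
5. Ring order: δ-lactone (step 6), then carbocycle/bicyclo[2.2.2]octane and oxane together (step 11).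

Key step: step 11

Assumption: β-keto-δ-lactone 12 is written as its 4-hydroxy enol tautomer, and enantiopure 1 is taken as purchasable (otherwise two routine steps from (2S,3S)-butane-2,3-diol).

Step 1
Reactants: 1 (2S,3S)-2,3-dimethyloxirane
Product: 2 (2S,3S)-3-methylhex-4-yn-2-ol
Conditions: 1-propynyllithium, BF3·OEt2, THF, −78 °C
Reagents that add atoms: 1-propynyllithium, [Li]C#CC
Why: Yamaguchi–Hirao alkynylation opens the C2-symmetric trans-epoxide by SN2 attack with inversion at the attacked carbon (both carbons are equivalent, so there is no regiochemical issue), which should give the 2,3-syn alcohol as one enantiomer.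

Step 2
Reactants: 2 (2S,3S)-3-methylhex-4-yn-2-ol
Product: 3 (2S,3S,4E)-3-methylhex-4-en-2-ol
Conditions: Na, NH3(l), THF, −33 °C; NH4Cl
Reagents that add atoms: none
Why: Dissolving-metal reduction of the internal alkyne runs through the trans vinyl radical anion and should give the (E)-alkene without touching the two stereocentres.

Step 3
Reactants: 4 (S)-4-benzyl-3-propionyloxazolidin-2-one
Product: 6 (S)-4-benzyl-3-[(R)-2-methyl-3-oxopentanoyl]oxazolidin-2-one, via lithium enolate 5 (not isolated)
Conditions: LDA, THF, −78 °C; EtCOCl, −78 °C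
Reagents that add atoms: propionyl chloride, CCC(=O)Cl
Why: Evans-type C-acylation of the chelated (Z)-lithium enolate on the face away from the benzyl group sets the (R)-methyl centre, which allylic 1,3-strain in the imide protects from enolisation.

Step 4
Reactants: 7 methyl (R)-3-hydroxy-2-methylpropanoate
Product: 8 methyl (R)-3-(tert-butyldimethylsilyloxy)-2-methylpropanoate
Conditions: TBSCl, imidazole, CH2Cl2, rt
Reagents that add atoms: tert-butyldimethylsilyl chloride, CC(C)(C)[Si](C)(C)Cl
Why: Standard silylation of the primary alcohol, which leaves the stereocentre untouched.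

Step 5
Reactants: 8 methyl (R)-3-(tert-butyldimethylsilyloxy)-2-methylpropanoate
Product: 9 (R)-3-(tert-butyldimethylsilyloxy)-2-methylpropanal
Conditions: DIBAL-H, CH2Cl2, −78 °C; aqueous work-up
Reagents that add atoms: none
Why: Partial DIBAL-H reduction stops at the tetrahedral aluminate at −78 °C and should release the aldehyde on work-up without epimerisation.

Step 6
Reactants: 6 (S)-4-benzyl-3-[(R)-2-methyl-3-oxopentanoyl]oxazolidin-2-one; 9 (R)-3-(tert-butyldimethylsilyloxy)-2-methylpropanal
Product: 12 (5S,6S)-6-[(2R)-1-(tert-butyldimethylsilyloxy)propan-2-yl]-4-hydroxy-3,5-dimethyl-5,6-dihydro-2H-pyran-2-one, via boron enolate 10 (not isolated), via aldol adduct 11 (not isolated)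
Conditions: c-Hex2BCl, EtNMe2, Et2O, 0 °C; 9, −78 to −20 °C; H2O2, MeOH, pH 7 buffer; then DBU (cat.), CH2Cl2, rt
Reagents that add atoms: none
Why: In this Evans-type β-ketoimide anti-aldol the (E)-boron enolate reacts through a Zimmerman–Traxler chair under control of the C2 methyl centre of 6 (2,4-anti, 4,5-anti) in the matched Felkin sense of 9, which sets C5 and C6 of the lactone (5,6-trans), and the δ-hydroxyl then acylates itself on the imide carbonyl (lactonisation) with loss of the auxiliary and of the now enolised C2 centre.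

Step 7
Reactants: 12 (5S,6S)-6-[(2R)-1-(tert-butyldimethylsilyloxy)propan-2-yl]-4-hydroxy-3,5-dimethyl-5,6-dihydro-2H-pyran-2-one; 3 (2S,3S,4E)-3-methylhex-4-en-2-ol
Product: 13 (5S,6S)-6-[(2R)-1-(tert-butyldimethylsilyloxy)propan-2-yl]-3,5-dimethyl-4-{[(2R,3S,4E)-3-methylhex-4-en-2-yl]oxy}-5,6-dihydro-2H-pyran-2-one
Conditions: PPh3, DIAD, toluene, 0 °C to rt
Reagents that add atoms: none
Why: Mitsunobu O-alkylation of the acidic vinylogous acid proceeds by SN2 with inversion at the carbinol carbon of 3, which turns the 2,3-syn alcohol into the 2,3-anti ether needed for an all-equatorial chair in step 11.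

Step 8
Reactants: 13 silyl ether from step 7
Product: 14 (5S,6S)-6-[(2R)-1-hydroxypropan-2-yl]-3,5-dimethyl-4-{[(2R,3S,4E)-3-methylhex-4-en-2-yl]oxy}-5,6-dihydro-2H-pyran-2-one
Conditions: HF·pyridine, THF, 0 °C
Reagents that add atoms: none
Why: Fluoride-mediated desilylation removes the primary TBS ether, and the vinylogous carbonate and the alkene are inert to buffered HF.

Step 9
Reactants: 14 primary alcohol from step 8
Product: 15 (2S)-2-[(2R,3S)-3,5-dimethyl-4-{[(2R,3S,4E)-3-methylhex-4-en-2-yl]oxy}-6-oxo-3,6-dihydro-2H-pyran-2-yl]propanal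
Conditions: Dess–Martin periodinane, CH2Cl2, 0 °C to rt
Reagents that add atoms: none
Why: Dess–Martin oxidation works without base, so it should stop at the aldehyde and avoid β-elimination of the lactone oxygen or epimerisation of the α-centre.

Step 10
Reactants: 15 aldehyde from step 9
Product: 16 (5S,6S)-6-[(2R)-but-3-yn-2-yl]-3,5-dimethyl-4-{[(2R,3S,4E)-3-methylhex-4-en-2-yl]oxy}-5,6-dihydro-2H-pyran-2-one
Conditions: TMSCHN2, LDA, THF, −78 °C; 15, −78 to 0 °C
Reagents that add atoms: (trimethylsilyl)diazomethane, C[Si](C)(C)C=[N+]=[N-]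
Why: In the Colvin rearrangement, addition of lithiated TMS-diazomethane, Peterson-type loss of silanolate, loss of N2 and a 1,2-H shift of the alkylidene carbene give the terminal alkyne at low temperature, where carbonyl addition should outrun α-deprotonation.

Step 11
Reactants: 16 (5S,6S)-6-[(2R)-but-3-yn-2-yl]-3,5-dimethyl-4-{[(2R,3S,4E)-3-methylhex-4-en-2-yl]oxy}-5,6-dihydro-2H-pyran-2-one
Product: 18 tricyclic equatorial alcohol (8-methylidene spiro-lactone; 4'-OH equatorial), via oxocarbenium ion 17 (not isolated)
Conditions: [(JohnPhos)Au(NCMe)]SbF6 (5 mol%), H2O (3 equiv), CH2Cl2, 0 °C to rt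
Reagents that add atoms: water, O
Why: Proposed new method: cationic gold(I) activates the terminal alkyne, the nucleophilic C3 of the vinylogous carbonate (the O-alkyl ether of a β-keto-lactone enol, i.e. a Conia-ene nucleophile that cannot lose a proton) attacks the internal alkyne carbon anti to gold, the C4 oxocarbenium ion 17 so formed is trapped by the tethered (E)-alkene in a Prins cyclisation, water captures the C4' cation, and the released proton protodeaurates the vinylgold. The closest known reaction types are the gold(I) Conia-ene and silyl-enol-ether/alkyne carbocyclisations, the acid-promoted Prins cyclisation of homoallyl vinylogous carbonates and the Mukaiyama aldol–Prins cascade of homoallyl enol ethers, which differ only in the electrophile that starts the sequence, and a soft π-acid is chosen because it is not sequestered by the Lewis-basic lactone carbonyl. Ring closures: the carbocycle, and with it the 2-oxabicyclo[2.2.2]octane, closes by 6-exo-dig attack through a boat lactone whose trans C5-methyl and C6 side chain are diaxial (a conformer favoured by allylic strain with the 4-alkoxy group), and the oxane closes by 6-endo-trig Prins attack through a chair. Stereocontrol: the quaternary bridgehead is fixed by the tether, since the alkyne on C6 reaches only one face of C3; the spiro carbon is set by alkene attack on the oxocarbenium face anti to the neighbouring C5 methyl, which is also the face that places the smaller CH(CH3) branch axial and the quaternary carbon equatorial in a chair with both tether methyls equatorial (matched pairing of 3 and 12); the (E)-alkene places the C3' methyl equatorial and water adds equatorially, anti to the new C–C bond. Selectivity needed: C3 and not C4 must bond to the alkyne, and the internal rather than the terminal alkyne carbon must be attacked, which the push–pull polarity of the enol ether (cation stabilised only at the oxygen-bearing carbon) and Markovnikov activation of a terminal alkyne secure, while the alkynophilicity of gold leaves the disubstituted alkene idle until the cation appears.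

Step 12
Reactants: 18 tricyclic equatorial alcohol
Product: 19 tricyclic oxan-4'-one
Conditions: Dess–Martin periodinane, CH2Cl2, rt
Reagents that add atoms: none
Why: Dess–Martin oxidation of the only hydroxyl gives the oxanone under non-basic conditions, and its two α-methyl groups are already equatorial, so there is no driving force for epimerisation or for retro-oxa-Michael opening.

Step 13
Reactants: 19 tricyclic oxan-4'-one
Product: 20 tricyclic axial alcohol
Conditions: L-Selectride, THF, −78 °C; H2O2, pH 7 buffer
Reagents that add atoms: none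
Why: In this substrate-controlled ketone reduction the bulky hydride attacks from the equatorial side because the axial face is closed by the axial CH(CH3) branch on the spiro carbon (1,3-diaxial), which sets the axial C4' alcohol, and the lactone and the 1,1-disubstituted alkene are inert at −78 °C.

Step 14
Reactants: 20 tricyclic axial alcohol
Product: 21 tricyclic acetate (8-methylidene analogue of the target)
Conditions: Ac2O, DMAP, pyridine, 50 °C
Reagents that add atoms: acetic anhydride, CC(=O)OC(C)=O
Why: DMAP-catalysed acylation with retention at carbon, with warming to compensate for the hindered axial position.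

Step 15
Reactants: 21 tricyclic acetate
Product: 23 CNP0257416.1, via ozonide 22 (not isolated)
Conditions: O3, CH2Cl2, −78 °C; Me2S, −78 °C to rt
Reagents that add atoms: ozone, [O-][O+]=O
Why: Ozonolysis of the only alkene removes the auxiliary methylene carbon and unveils the ketone, and the neutral reductive work-up avoids epimerisation next to the new ketone and retro-Claisen opening of the non-enolisable β-keto-lactone.

**Compound list**
1 | (2S,3S)-2,3-dimethyloxirane | C[C@@H]1O[C@H]1C | starting material
2 | (2S,3S)-3-methylhex-4-yn-2-ol | CC#C[C@H](C)[C@H](C)O | intermediate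
3 | (2S,3S,4E)-3-methylhex-4-en-2-ol | C/C=C/[C@H](C)[C@H](C)O | intermediate
4 | (S)-4-benzyl-3-propionyloxazolidin-2-one | CCC(=O)N1[C@@H](Cc2ccccc2)COC1=O | starting material
5 | lithium (Z)-enolate of 4 | C/C=C(\O[Li])N1[C@@H](Cc2ccccc2)COC1=O | intermediate
6 | (S)-4-benzyl-3-[(R)-2-methyl-3-oxopentanoyl]oxazolidin-2-one | CCC(=O)[C@@H](C)C(=O)N1[C@@H](Cc2ccccc2)COC1=O | intermediate
7 | methyl (R)-3-hydroxy-2-methylpropanoate | COC(=O)[C@H](C)CO | starting material
8 | methyl (R)-3-(tert-butyldimethylsilyloxy)-2-methylpropanoate | COC(=O)[C@H](C)CO[Si](C)(C)C(C)(C)C | intermediate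
9 | (R)-3-(tert-butyldimethylsilyloxy)-2-methylpropanal | O=C[C@H](C)CO[Si](C)(C)C(C)(C)C | intermediate
10 | (E)-dicyclohexylboron enolate of 6 | C/C=C(/OB(C1CCCCC1)C1CCCCC1)[C@@H](C)C(=O)N1[C@@H](Cc2ccccc2)COC1=O | intermediate
11 | (S)-4-benzyl-3-[(2R,4S,5S,6R)-7-(tert-butyldimethylsilyloxy)-5-hydroxy-2,4,6-trimethyl-3-oxoheptanoyl]oxazolidin-2-one | O=C1OC[C@H](Cc2ccccc2)N1C(=O)[C@H](C)C(=O)[C@@H](C)[C@@H](O)[C@H](C)CO[Si](C)(C)C(C)(C)C | intermediate
12 | (5S,6S)-6-[(2R)-1-(tert-butyldimethylsilyloxy)propan-2-yl]-4-hydroxy-3,5-dimethyl-5,6-dihydro-2H-pyran-2-one | OC1=C(C)C(=O)O[C@H]([C@@H]1C)[C@H](C)CO[Si](C)(C)C(C)(C)C | intermediate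
13 | (5S,6S)-6-[(2R)-1-(tert-butyldimethylsilyloxy)propan-2-yl]-3,5-dimethyl-4-{[(2R,3S,4E)-3-methylhex-4-en-2-yl]oxy}-5,6-dihydro-2H-pyran-2-one | C/C=C/[C@H](C)[C@@H](C)OC1=C(C)C(=O)O[C@H]([C@@H]1C)[C@H](C)CO[Si](C)(C)C(C)(C)C | intermediate
14 | (5S,6S)-6-[(2R)-1-hydroxypropan-2-yl]-3,5-dimethyl-4-{[(2R,3S,4E)-3-methylhex-4-en-2-yl]oxy}-5,6-dihydro-2H-pyran-2-one | C/C=C/[C@H](C)[C@@H](C)OC1=C(C)C(=O)O[C@H]([C@@H]1C)[C@H](C)CO | intermediate
15 | (2S)-2-[(2R,3S)-3,5-dimethyl-4-{[(2R,3S,4E)-3-methylhex-4-en-2-yl]oxy}-6-oxo-3,6-dihydro-2H-pyran-2-yl]propanal | C/C=C/[C@H](C)[C@@H](C)OC1=C(C)C(=O)O[C@H]([C@@H]1C)[C@H](C)C=O | intermediate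
16 | (5S,6S)-6-[(2R)-but-3-yn-2-yl]-3,5-dimethyl-4-{[(2R,3S,4E)-3-methylhex-4-en-2-yl]oxy}-5,6-dihydro-2H-pyran-2-one | C/C=C/[C@H](C)[C@@H](C)OC1=C(C)C(=O)O[C@H]([C@@H]1C)[C@H](C)C#C | intermediate
17 | bicyclic oxocarbenium ion (gold on the exocyclic methylene carbon omitted) | C/C=C/[C@H](C)[C@@H](C)[O+]=C1[C@@H](C)[C@H]2OC(=O)[C@]1(C)C(=C)[C@H]2C | intermediate
18 | 4'-hydroxy-3',4,5',6,6',7-hexamethyl-8-methylidenespiro[2-oxabicyclo[2.2.2]octane-5,2'-oxan]-3-one, 4'-OH equatorial (4'-epimer of 20), all other centres as in 23 | O[C@H]1[C@H](C)[C@@H](C)O[C@@]2([C@@H]1C)[C@@H](C)[C@H]1OC(=O)[C@]2(C)C(=C)[C@H]1C | intermediate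
19 | 3',4,5',6,6',7-hexamethyl-8-methylidenespiro[2-oxabicyclo[2.2.2]octane-5,2'-oxane]-3,4'-dione, all centres as in 23 | O=C1[C@H](C)[C@@H](C)O[C@@]2([C@@H]1C)[C@@H](C)[C@H]1OC(=O)[C@]2(C)C(=C)[C@H]1C | intermediate
20 | 4'-hydroxy-3',4,5',6,6',7-hexamethyl-8-methylidenespiro[2-oxabicyclo[2.2.2]octane-5,2'-oxan]-3-one, 4'-OH axial, all centres as in 23 | O[C@@H]1[C@H](C)[C@@H](C)O[C@@]2([C@@H]1C)[C@@H](C)[C@H]1OC(=O)[C@]2(C)C(=C)[C@H]1C | intermediate
21 | 3',4,5',6,6',7-hexamethyl-8-methylidene-3-oxospiro[2-oxabicyclo[2.2.2]octane-5,2'-oxan]-4'-yl acetate, all centres as in 23 | CC(=O)O[C@@H]1[C@H](C)[C@@H](C)O[C@@]2([C@@H]1C)[C@@H](C)[C@H]1OC(=O)[C@]2(C)C(=C)[C@H]1C | intermediate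
22 | secondary ozonide (spiro-1,2,4-trioxolane at C8) of 21 | CC(=O)O[C@@H]1[C@H](C)[C@@H](C)O[C@@]2([C@@H]1C)[C@@H](C)[C@H]1OC(=O)[C@]2(C)C3(OOCO3)[C@H]1C | intermediate
23 | CNP0257416.1, (1R,3'R,4S,4'R,5S,5'R,6S,6'R,7S)-3',4,5',6,6',7-hexamethyl-3,8-dioxospiro[2-oxabicyclo[2.2.2]octane-5,2'-oxan]-4'-yl acetate | CC(=O)O[C@@H]1[C@H](C)[C@@H](C)O[C@@]2([C@@H]1C)[C@@H](C)[C@H]1OC(=O)[C@]2(C)C(=O)[C@H]1C | target

**Totals:** 15 steps in all. The longest linear sequence is 12 steps (steps 4–15, from 7).

**Steps most likely to fail**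

1. **Step 11 (proposed new method).**
   - What may go wrong: water or the lactone carbonyl oxygen may add to the gold-activated alkyne faster than the deactivated enol-ether carbon, which is plain hydration. Water may also intercept the oxocarbenium ion before the Prins closure, which amounts to hydrolytic loss of the homoallyl group.
   - Fallback (known chemistry): it sets out from 16 and returns at 18, and it separates the two bond formations. Trifluoroacetic acid in CH2Cl2 protonates the enol-ether carbon, and the Brønsted-acid Prins cyclisation of homoallyl vinylogous carbonates should give the spiro-lactone trifluoroacetate F1. Brief methanolysis (K2CO3, MeOH, 0 °C) gives the spiro-lactone alcohol F2. Bromoboration–protonolysis of the terminal alkyne (B-bromo-9-BBN, then AcOH) gives the 2-bromoalkene F3. Palladium-catalysed intramolecular α-alkenylation of the lactone enolate (Pd2(dba)3, t-Bu3P, KHMDS 2.2 equiv, toluene) then closes the same bond, with the tether again fixing the quaternary centre, and delivers 18.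

2. **Step 7.**
   - What may go wrong: SN2 displacement at the β-branched secondary carbinol may be outrun by elimination of the oxyphosphonium ion, or by alkylation of the ambident lactone anion at carbon or at the other oxygen.
   - Fallback: it sets out from 3 and 12 and returns at 13. The C–O bond is made at the sp2 carbon with retention at the carbinol, instead of at the sp3 carbon with inversion. Alcohol 3 is first inverted with the small, acidic 4-nitrobenzoic acid (Mitsunobu inversion) to the inverted 4-nitrobenzoate F4, which is methanolysed to the 2,3-anti alcohol F5. Lactone 12 is converted with (COCl)2 and catalytic DMF into the vinylogous acid chloride F6. The sodium alkoxide of F5 then adds to F6 and expels chloride (vinylogous acyl substitution) to give 13.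

3. **Step 10.**
   - What may go wrong: deprotonation of the β-acyloxy aldehyde may compete with carbonyl addition, causing E1cB opening of the lactone or epimerisation of the α-centre.
   - Fallback: it sets out from 15 and returns at 16, and it replaces the diazo/carbene homologation by an olefination–elimination sequence. Neutral Ramirez olefination (CBr4, PPh3, Zn, CH2Cl2) gives the 1,1-dibromoalkene F7. Palladium-catalysed hydrogenolysis of the trans C–Br bond (Bu3SnH, Pd(PPh3)4) gives the (Z)-1-bromoalkene F8. Anti-elimination with DBU gives 16.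

**Further compounds**
F1 | step 11 | spiro-lactone trifluoroacetate (equatorial 4'-ester, lactone α-carbon unassigned) | FC(F)(F)C(=O)O[C@H]1[C@H](C)[C@@H](C)O[C@@]2([C@@H]1C)[C@@H](C)[C@@H](OC(=O)C2C)[C@H](C)C#C
F2 | step 11 | spiro-lactone alcohol | O[C@H]1[C@H](C)[C@@H](C)O[C@@]2([C@@H]1C)[C@@H](C)[C@@H](OC(=O)C2C)[C@H](C)C#C
F3 | step 11 | 2-bromoalkene | O[C@H]1[C@H](C)[C@@H](C)O[C@@]2([C@@H]1C)[C@@H](C)[C@@H](OC(=O)C2C)[C@H](C)C(Br)=C
F4 | step 7 | (2R,3S,4E)-3-methylhex-4-en-2-yl 4-nitrobenzoate | C/C=C/[C@H](C)[C@@H](C)OC(=O)c1ccc(cc1)[N+](=O)[O-]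
F5 | step 7 | (2R,3S,4E)-3-methylhex-4-en-2-ol | C/C=C/[C@H](C)[C@@H](C)O
F6 | step 7 | (5S,6S)-6-[(2R)-1-(tert-butyldimethylsilyloxy)propan-2-yl]-4-chloro-3,5-dimethyl-5,6-dihydro-2H-pyran-2-one | ClC1=C(C)C(=O)O[C@H]([C@@H]1C)[C@H](C)CO[Si](C)(C)C(C)(C)C
F7 | step 10 | 1,1-dibromoalkene from 15 | C/C=C/[C@H](C)[C@@H](C)OC1=C(C)C(=O)O[C@H]([C@@H]1C)[C@H](C)C=C(Br)Br
F8 | step 10 | (Z)-1-bromoalkene | C/C=C/[C@H](C)[C@@H](C)OC1=C(C)C(=O)O[C@H]([C@@H]1C)[C@H](C)/C=C\Br
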